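The pyran ring's O2–C1 bond is treated as the bond made by an oxa-6π electrocyclization. The ring-opened valence isomer is a cyclohexanone with two exocyclic alkenes, C8a=C1 and C4a=C4, the latter carrying the C3 propenyl ketone cis to C8a. A single palladium-catalysed carbonylative cascade assembles this dienone from an acyclic chain: it closes the carbocycle (C8a–C4a), inserts CO as C3 and couples the propenyl group, and the pyran ring then closes spontaneously. The substrate is an α-bromo vinyl ketone tethered to a terminal alkyne that already holds the C6 silyl ether and the C7 methyl and aryl ester groups.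

Key step: step 14

Remark: atoms are numbered as in 1H-isochromene; the target is (6R,7S) with O6 and O7 trans, which anti opening of a Z-enynol epoxide delivers; 1, 5, 10 and 22 are assumed to be purchasable as the isomers named.

Step 1
Reactants: 1 2,4-dihydroxy-6-methylbenzaldehyde
Product: 2 4-[(tert-butyldimethylsilyl)oxy]-2-hydroxy-6-methylbenzaldehyde
Conditions: TBSCl (1.05 equiv), imidazole, CH2Cl2, 0 °C
Reagents that add atoms: tert-butyldimethylsilyl chloride, CC(C)(C)[Si](C)(C)Cl
Why: Silyl ether formation should occur only at the 4-hydroxyl, because the 2-hydroxyl is locked in an intramolecular hydrogen bond to the aldehyde and is the more hindered and less nucleophilic of the two (regioselective O-silylation).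

Step 2
Reactants: 2 4-silyloxy-2-hydroxy aldehyde
Product: 3 4-[(tert-butyldimethylsilyl)oxy]-2-methoxy-6-methylbenzaldehyde
Conditions: MeI, Ag2O, CH2Cl2, 40 °C, dark
Reagents that add atoms: iodomethane, CI
Why: Purdie methylation (Ag2O-assisted Williamson etherification) should alkylate the remaining chelated phenol under non-nucleophilic, essentially neutral conditions, so that the aryl silyl ether is neither cleaved nor transferred.

Step 3
Reactants: 3 4-silyloxy-2-methoxy aldehyde
Product: 4 4-[(tert-butyldimethylsilyl)oxy]-2-methoxy-6-methylbenzoic acid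
Conditions: NaClO2, NaH2PO4, 2-methylbut-2-ene, t-BuOH/H2O, rt
Reagents that add atoms: sodium chlorite, [Na+].[O-]Cl=O
Why: Pinnick oxidation converts hindered, electron-rich benzaldehydes into benzoic acids at buffered pH, the alkene scavenging the hypochlorite by-product so that ring chlorination and loss of the silyl ether are avoided.

Step 4
Reactants: 5 (Z)-3-methylpent-2-en-4-yn-1-ol
Product: 6 [(2R,3S)-3-ethynyl-3-methyloxiran-2-yl]methanol
Conditions: Ti(OiPr)4 (10 mol%), D-(−)-diisopropyl tartrate (12 mol%), t-BuOOH, 4 Å MS, CH2Cl2, −20 °C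
Reagents that add atoms: tert-butyl hydroperoxide, CC(C)(C)OO
Why: Sharpless asymmetric epoxidation of the primary allylic alcohol: with the D-(−)-tartrate the titanium peroxide should deliver oxygen to the face that gives the (2R,3S)-epoxide, which fixes C6 as R at once, places CH2OH and ethynyl cis (from the Z alkene) and prepares C7 for inversion in the next step.

Step 5
Reactants: 6 epoxy alcohol, 4 aryl acid
Product: 7 (2R,3R)-1,2-dihydroxy-3-methylpent-4-yn-3-yl 4-[(tert-butyldimethylsilyl)oxy]-2-methoxy-6-methylbenzoate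
Conditions: Ti(OiPr)4 (1.5 equiv), CH2Cl2, rt
Reagents that add atoms: none
Why: Titanium-alkoxide-mediated C3-selective opening of a 2,3-epoxy alcohol by a carboxylic acid: within the titanium chelate the carboxylate should attack the tertiary propargylic carbon anti to the epoxide oxygen, so that C7 is set by SN2 inversion, C6 is untouched, and the hindered ester arises without acylation of a tertiary alcohol.

Step 6
Reactants: 7 diol ester
Product: 9 (2R)-2-[(2R)-oxiran-2-yl]but-3-yn-2-yl 4-[(tert-butyldimethylsilyl)oxy]-2-methoxy-6-methylbenzoate, via primary tosylate 8 (not isolated)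
Conditions: TsCl, Et3N, Bu2SnO (cat.), CH2Cl2, 0 °C → rt; then DBU, rt
Reagents that add atoms: none
Why: Tin-catalysed selective sulfonylation of the primary hydroxyl followed by base-induced intramolecular Williamson closure (3-exo-tet) by the neopentyl-type secondary hydroxyl should give the terminal epoxide with retention at C6, since only the C5–O bond is broken.

Step 7
Reactants: 9 terminal epoxide, 10 trimethylsilylacetylene
Product: 12 (3R,4R)-4-hydroxy-3-methyl-7-(trimethylsilyl)hepta-1,6-diyn-3-yl 4-[(tert-butyldimethylsilyl)oxy]-2-methoxy-6-methylbenzoate, via lithium (trimethylsilyl)acetylide 11 (not isolated)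
Conditions: n-BuLi, THF, −78 °C; BF3·OEt2; then 9, −78 °C
Reagents that add atoms: none
Why: Yamaguchi alkynylation (BF3-promoted epoxide opening by a lithium acetylide) should take place at the unsubstituted C5 at −78 °C, where the weakly basic alkynylborate neither attacks the hindered ester nor metalates the substrate's own alkyne, and C6 keeps its configuration.

Step 8
Reactants: 12 homopropargylic alcohol
Product: 13 (3R,4R)-4-[(tert-butyldimethylsilyl)oxy]-3-methyl-7-(trimethylsilyl)hepta-1,6-diyn-3-yl 4-[(tert-butyldimethylsilyl)oxy]-2-methoxy-6-methylbenzoate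
Conditions: TBSOTf, 2,6-lutidine, CH2Cl2, −78 → 0 °C
Reagents that add atoms: tert-butyldimethylsilyl trifluoromethanesulfonate, CC(C)(C)[Si](C)(C)OS(=O)(=O)C(F)(F)F
Why: Silyl triflate with 2,6-lutidine is the standard method for silylating a hindered secondary alcohol beside a quaternary carbon, and the ether blocks O7-to-O6 acyl migration and hydroxyl participation in all later steps.

Step 9
Reactants: 13 bis-silyl diyne ester
Product: 14 (3S,4R)-4-[(tert-butyldimethylsilyl)oxy]-3-methyl-2-oxo-7-(trimethylsilyl)hept-6-yn-3-yl 4-[(tert-butyldimethylsilyl)oxy]-2-methoxy-6-methylbenzoate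
Conditions: Ph3PAuNTf2 (2 mol%), H2O (5 equiv), 1,4-dioxane, rt
Reagents that add atoms: water, O
Why: Gold-catalysed hydration of a terminal propargylic ester with neighbouring-group assistance (5-exo-dig attack of the ester carbonyl, then hydrolysis of the dioxolanylium ion) should give the α-acyloxy methyl ketone with Markovnikov regiochemistry and an intact C7–O bond, while the silyl-capped alkyne, which lacks such assistance, is left alone.

Step 10
Reactants: 14 methyl ketone with silyl-capped alkyne
Product: 15 (3S,4R)-4-[(tert-butyldimethylsilyl)oxy]-3-methyl-2-oxohept-6-yn-3-yl 4-[(tert-butyldimethylsilyl)oxy]-2-methoxy-6-methylbenzoate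
Conditions: AgNO3 (10 mol%), acetone/H2O, rt
Reagents that add atoms: none
Why: Silver-catalysed protodesilylation cleaves the C–Si bond of a 1-silylalkyne through a silver acetylide under neutral aqueous conditions that do not affect oxygen-bound silyl groups, the hindered ester or the ketone.

Step 11
Reactants: 15 methyl ketone with terminal alkyne
Product: 19 (4S,5R)-5-[(tert-butyldimethylsilyl)oxy]-4-methyl-3-oxooct-1-en-7-yn-4-yl 4-[(tert-butyldimethylsilyl)oxy]-2-methoxy-6-methylbenzoate, via silyl enol ether 16 (not isolated), via Mannich base 17 (not isolated), via methiodide 18 (not isolated)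
Conditions: TMSOTf, Et3N, CH2Cl2, 0 °C; (Me2N=CH2)I, rt; MeI, Et2O; then aq NaHCO3, rt
Reagents that add atoms: Eschenmoser's salt (N,N-dimethylmethyleneiminium iodide), C=[N+](C)C.[I-]
Why: Mannich α-methylenation: the methyl group is the only enolizable position (C7 is quaternary), its silyl enol ether is aminomethylated by the iminium salt, and quaternization followed by E1cB loss of trimethylamine with bicarbonate should release the vinyl ketone.

Step 12
Reactants: 19 vinyl ketone
Product: 21 (4S,5R)-2-bromo-5-[(tert-butyldimethylsilyl)oxy]-4-methyl-3-oxooct-1-en-7-yn-4-yl 4-[(tert-butyldimethylsilyl)oxy]-2-methoxy-6-methylbenzoate, via dibromo ketone 20 (not isolated)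
Conditions: Br2 (1.0 equiv), CH2Cl2, −78 °C; then Et3N, −78 → 0 °C
Reagents that add atoms: bromine, BrBr
Why: Bromination–dehydrobromination of an enone: bromine adds across the vinyl ketone and triethylamine then removes the acidic α-hydrogen with loss of the β-bromide, which leaves bromine on C8a, while one equivalent added slowly at low temperature should be consumed by the enone before the isolated alkyne or the silyloxyarene can react.

Step 13
Reactants: 22 (E)-1-bromoprop-1-ene
Product: 24 (E)-tributyl(prop-1-en-1-yl)stannane, via (E)-prop-1-enyllithium 23 (not isolated)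
Conditions: t-BuLi (2 equiv), Et2O, −78 °C; then Bu3SnCl, −78 °C → rt
Reagents that add atoms: tributyltin chloride, CCCC[Sn](Cl)(CCCC)CCCC
Why: Bromine–lithium exchange on an alkenyl bromide and stannylation of the resulting alkenyllithium both proceed with retention of alkene geometry, so the E bromide should give the E stannane.

Step 14
Reactants: 21 α-bromo enone alkyne, 24 (E)-propenylstannane
Product: 26 (6R,7S)-6-[(tert-butyldimethylsilyl)oxy]-7-methyl-8-oxo-3-[(1E)-prop-1-en-1-yl]-5,6,7,8-tetrahydro-1H-isochromen-7-yl 4-[(tert-butyldimethylsilyl)oxy]-2-methoxy-6-methylbenzoate, via cis-dienone 25 (not isolated)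
Conditions: Pd(PPh3)4 (10 mol%), CO (1 atm), toluene, 80 °C, 24 added over 6 h
Reagents that add atoms: carbon monoxide, [C-]#[O+]
Why: Proposed new method: oxidative addition of zerovalent palladium into the C8a–Br bond of 21 should be followed by intramolecular syn-carbopalladation of the C4a≡C4 triple bond, migratory insertion of CO at C4, transmetalation of the propenyl group from 24 and reductive elimination, which releases dienone 25; its O=C3–C4=C4a–C8a=C1 array then closes by thermal disrotatory oxa-6π electrocyclization to 26. The closest known reaction types are cyclocarbopalladation cascades of halo-alkynes terminated by carbonylative Stille coupling and the spontaneous closure of cis-dienones to 2H-pyrans; new here are the α-bromo enone as the starting alkenyl halide and the merger of both events. The carbocycle closes in the 6-exo-dig mode (C8a–C4a bond) and the pyran ring by the six-electron electrocyclization (O2–C1 bond). No stereocentre is created: C6 and C7 are carried through untouched (C7 bears no hydrogen, so neither epimerization nor β-elimination is possible), and the only new stereo-element, the C4a=C4 geometry, is fixed by the syn addition, which places the acyl group cis to C8a as the electrocyclization requires. The step needs ring closure to precede both CO uptake and coupling at C8a, and CO insertion to precede coupling at C4: the tether makes the 6-exo insertion intramolecular, only one atmosphere of CO is used and 24 is added by syringe pump, while the acylpalladium cannot add to the adjacent C8a=C1 alkene except through disfavoured 4-exo or 5-endo closures. The closed form should be the resting state because it is the push–pull vinylogous ester that the target itself displays.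

Step 15
Reactants: 26 bis-silylated target
Product: 27 (6R,7S)-6-hydroxy-7-methyl-8-oxo-3-[(1E)-prop-1-en-1-yl]-5,6,7,8-tetrahydro-1H-isochromen-7-yl 4-hydroxy-2-methoxy-6-methylbenzoate (CNP0187389.3)
Conditions: HF·pyridine, pyridine, THF, 0 °C → rt
Reagents that add atoms: none
Why: Fluoride-mediated desilylation with buffered HF·pyridine should cleave the aryl and the alkyl silyl ether without generating an alkoxide, which avoids O7-to-O6 acyl migration, retro-aldol cleavage and vinylogous β-elimination, and leaves both stereocentres untouched.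

Compound list
1 | 2,4-dihydroxy-6-methylbenzaldehyde | Cc1cc(O)cc(O)c1C=O | starting material
2 | 4-[(tert-butyldimethylsilyl)oxy]-2-hydroxy-6-methylbenzaldehyde | Cc1cc(O[Si](C)(C)C(C)(C)C)cc(O)c1C=O | intermediate
3 | 4-[(tert-butyldimethylsilyl)oxy]-2-methoxy-6-methylbenzaldehyde | COc1cc(O[Si](C)(C)C(C)(C)C)cc(C)c1C=O | intermediate
4 | 4-[(tert-butyldimethylsilyl)oxy]-2-methoxy-6-methylbenzoic acid | COc1cc(O[Si](C)(C)C(C)(C)C)cc(C)c1C(=O)O | intermediate
5 | (Z)-3-methylpent-2-en-4-yn-1-ol | OC/C=C(\C#C)C | starting material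
6 | [(2R,3S)-3-ethynyl-3-methyloxiran-2-yl]methanol | C#C[C@]1(C)O[C@@H]1CO | intermediate
7 | (2R,3R)-1,2-dihydroxy-3-methylpent-4-yn-3-yl 4-[(tert-butyldimethylsilyl)oxy]-2-methoxy-6-methylbenzoate | C#C[C@@](C)(OC(=O)c1c(C)cc(O[Si](C)(C)C(C)(C)C)cc1OC)[C@H](O)CO | intermediate
8 | (2R,3R)-2-hydroxy-3-methyl-1-(tosyloxy)pent-4-yn-3-yl 4-[(tert-butyldimethylsilyl)oxy]-2-methoxy-6-methylbenzoate | C#C[C@@](C)(OC(=O)c1c(C)cc(O[Si](C)(C)C(C)(C)C)cc1OC)[C@H](O)COS(=O)(=O)c1ccc(C)cc1 | intermediate
9 | (2R)-2-[(2R)-oxiran-2-yl]but-3-yn-2-yl 4-[(tert-butyldimethylsilyl)oxy]-2-methoxy-6-methylbenzoate | C#C[C@@](C)(OC(=O)c1c(C)cc(O[Si](C)(C)C(C)(C)C)cc1OC)[C@H]1CO1 | intermediate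
10 | trimethylsilylacetylene | C[Si](C)(C)C#C | starting material
11 | lithium (trimethylsilyl)acetylide | [Li]C#C[Si](C)(C)C | intermediate
12 | (3R,4R)-4-hydroxy-3-methyl-7-(trimethylsilyl)hepta-1,6-diyn-3-yl 4-[(tert-butyldimethylsilyl)oxy]-2-methoxy-6-methylbenzoate | C#C[C@@](C)(OC(=O)c1c(C)cc(O[Si](C)(C)C(C)(C)C)cc1OC)[C@H](O)CC#C[Si](C)(C)C | intermediate
13 | (3R,4R)-4-[(tert-butyldimethylsilyl)oxy]-3-methyl-7-(trimethylsilyl)hepta-1,6-diyn-3-yl 4-[(tert-butyldimethylsilyl)oxy]-2-methoxy-6-methylbenzoate | C#C[C@@](C)(OC(=O)c1c(C)cc(O[Si](C)(C)C(C)(C)C)cc1OC)[C@H](O[Si](C)(C)C(C)(C)C)CC#C[Si](C)(C)C | intermediate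
14 | (3S,4R)-4-[(tert-butyldimethylsilyl)oxy]-3-methyl-2-oxo-7-(trimethylsilyl)hept-6-yn-3-yl 4-[(tert-butyldimethylsilyl)oxy]-2-methoxy-6-methylbenzoate | CC(=O)[C@@](C)(OC(=O)c1c(C)cc(O[Si](C)(C)C(C)(C)C)cc1OC)[C@H](O[Si](C)(C)C(C)(C)C)CC#C[Si](C)(C)C | intermediate
15 | (3S,4R)-4-[(tert-butyldimethylsilyl)oxy]-3-methyl-2-oxohept-6-yn-3-yl 4-[(tert-butyldimethylsilyl)oxy]-2-methoxy-6-methylbenzoate | CC(=O)[C@@](C)(OC(=O)c1c(C)cc(O[Si](C)(C)C(C)(C)C)cc1OC)[C@H](O[Si](C)(C)C(C)(C)C)CC#C | intermediate
16 | (3S,4R)-4-[(tert-butyldimethylsilyl)oxy]-3-methyl-2-[(trimethylsilyl)oxy]hept-1-en-6-yn-3-yl 4-[(tert-butyldimethylsilyl)oxy]-2-methoxy-6-methylbenzoate | C=C(O[Si](C)(C)C)[C@@](C)(OC(=O)c1c(C)cc(O[Si](C)(C)C(C)(C)C)cc1OC)[C@H](O[Si](C)(C)C(C)(C)C)CC#C | intermediate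
17 | (4S,5R)-5-[(tert-butyldimethylsilyl)oxy]-1-(dimethylamino)-4-methyl-3-oxooct-7-yn-4-yl 4-[(tert-butyldimethylsilyl)oxy]-2-methoxy-6-methylbenzoate | CN(C)CCC(=O)[C@@](C)(OC(=O)c1c(C)cc(O[Si](C)(C)C(C)(C)C)cc1OC)[C@H](O[Si](C)(C)C(C)(C)C)CC#C | intermediate
18 | (4S,5R)-4-({4-[(tert-butyldimethylsilyl)oxy]-2-methoxy-6-methylbenzoyl}oxy)-5-[(tert-butyldimethylsilyl)oxy]-N,N,N,4-tetramethyl-3-oxooct-7-yn-1-aminium iodide | C[N+](C)(C)CCC(=O)[C@@](C)(OC(=O)c1c(C)cc(O[Si](C)(C)C(C)(C)C)cc1OC)[C@H](O[Si](C)(C)C(C)(C)C)CC#C.[I-] | intermediate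
19 | (4S,5R)-5-[(tert-butyldimethylsilyl)oxy]-4-methyl-3-oxooct-1-en-7-yn-4-yl 4-[(tert-butyldimethylsilyl)oxy]-2-methoxy-6-methylbenzoate | C=CC(=O)[C@@](C)(OC(=O)c1c(C)cc(O[Si](C)(C)C(C)(C)C)cc1OC)[C@H](O[Si](C)(C)C(C)(C)C)CC#C | intermediate
20 | (4S,5R)-1,2-dibromo-5-[(tert-butyldimethylsilyl)oxy]-4-methyl-3-oxooct-7-yn-4-yl 4-[(tert-butyldimethylsilyl)oxy]-2-methoxy-6-methylbenzoate (both C2 epimers) | BrCC(Br)C(=O)[C@@](C)(OC(=O)c1c(C)cc(O[Si](C)(C)C(C)(C)C)cc1OC)[C@H](O[Si](C)(C)C(C)(C)C)CC#C | intermediate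
21 | (4S,5R)-2-bromo-5-[(tert-butyldimethylsilyl)oxy]-4-methyl-3-oxooct-1-en-7-yn-4-yl 4-[(tert-butyldimethylsilyl)oxy]-2-methoxy-6-methylbenzoate | C=C(Br)C(=O)[C@@](C)(OC(=O)c1c(C)cc(O[Si](C)(C)C(C)(C)C)cc1OC)[C@H](O[Si](C)(C)C(C)(C)C)CC#C | intermediate
22 | (E)-1-bromoprop-1-ene | C/C=C/Br | starting material
23 | (E)-prop-1-enyllithium | C/C=C/[Li] | intermediate
24 | (E)-tributyl(prop-1-en-1-yl)stannane | C/C=C/[Sn](CCCC)(CCCC)CCCC | intermediate
25 | (1S,2R,4Z)-2-[(tert-butyldimethylsilyl)oxy]-1-methyl-5-methylidene-6-oxo-4-[(3E)-2-oxopent-3-en-1-ylidene]cyclohexyl 4-[(tert-butyldimethylsilyl)oxy]-2-methoxy-6-methylbenzoate | C=C1C(=O)[C@@](C)(OC(=O)c2c(C)cc(O[Si](C)(C)C(C)(C)C)cc2OC)[C@H](O[Si](C)(C)C(C)(C)C)C/C1=C/C(=O)/C=C/C | intermediate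
26 | (6R,7S)-6-[(tert-butyldimethylsilyl)oxy]-7-methyl-8-oxo-3-[(1E)-prop-1-en-1-yl]-5,6,7,8-tetrahydro-1H-isochromen-7-yl 4-[(tert-butyldimethylsilyl)oxy]-2-methoxy-6-methylbenzoate | C/C=C/C1=CC2=C(CO1)C(=O)[C@@](C)(OC(=O)c1c(C)cc(O[Si](C)(C)C(C)(C)C)cc1OC)[C@H](O[Si](C)(C)C(C)(C)C)C2 | intermediate
27 | (6R,7S)-6-hydroxy-7-methyl-8-oxo-3-[(1E)-prop-1-en-1-yl]-5,6,7,8-tetrahydro-1H-isochromen-7-yl 4-hydroxy-2-methoxy-6-methylbenzoate | C/C=C/C1=CC2=C(CO1)C(=O)[C@@](C)(OC(=O)c1c(C)cc(O)cc1OC)[C@H](O)C2 | target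

Total step count: 15. Longest linear sequence: 13 steps (steps 1–3, 5–12, 14 and 15).

Steps most likely to fail

Step 14 (the key step). The alkenylpalladium formed at C8a may couple with the stannane or take up CO before it adds to the alkyne, carbonylation at C4 may be outrun by direct coupling, or the bromo enone may oligomerize at 80 °C. The fallback makes the same bonds in two known operations and sets out from 21. Pd(PPh3)4 with hexamethylditin in toluene should effect oxidative addition, 6-exo-dig carbopalladation and tin transfer to give (Z)-alkenylstannane F1. A Stille ketone synthesis of F1 with (E)-but-2-enoyl chloride (PdCl2(PPh3)2, toluene, 60 °C) then installs the C3 ketone with retention, giving dienone 25. This closes on warming, and the fallback comes back to the route at 26.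

Step 12. Bromine may be taken up competitively by the terminal alkyne or by the electron-rich silyloxyarene, or the vinyl ketone may polymerize before it is brominated. The fallback avoids free bromine and the vinyl ketone and sets out from 15. Silyl enol ether 16 (TMSOTf, Et3N) is brominated with NBS at −78 °C to bromomethyl ketone F2. PPh3 in toluene gives phosphonium bromide F3, and aqueous Na2CO3 gives acyl ylide F4. NBS then gives bromo ylide F5, and Wittig methylenation of F5 with formaldehyde is run near room temperature, so that intramolecular attack of the ylide on the hindered ester stays slow. The fallback comes back at 21.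

Step 5. The hindered carboxylate may attack slowly, so that isopropoxide transfer, ionization at the tertiary propargylic carbon with loss of stereochemical integrity, or acyl migration intervenes. The fallback forms the ester by acylation and sets out from 6. Dilute aqueous HClO4 in THF opens the epoxide at the tertiary carbon with inversion to give triol F6. 2,2-Dimethoxypropane with PPTS protects the terminal 1,2-diol as acetonide F7. The lithium alkoxide of F7 (LiHMDS, THF, −78 °C) is acylated with acid chloride F8, made from 4 with oxalyl chloride and catalytic DMF, to give ester acetonide F9. Aqueous acetic acid then removes the acetonide, and the fallback comes back at 7.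

Further compounds
F1 | step 14 | (1S,2R,4Z)-2-[(tert-butyldimethylsilyl)oxy]-1-methyl-5-methylidene-6-oxo-4-[(trimethylstannyl)methylidene]cyclohexyl 4-[(tert-butyldimethylsilyl)oxy]-2-methoxy-6-methylbenzoate | C=C1C(=O)[C@@](C)(OC(=O)c2c(C)cc(O[Si](C)(C)C(C)(C)C)cc2OC)[C@H](O[Si](C)(C)C(C)(C)C)C/C1=C/[Sn](C)(C)C
F2 | step 12 | (3S,4R)-1-bromo-4-[(tert-butyldimethylsilyl)oxy]-3-methyl-2-oxohept-6-yn-3-yl 4-[(tert-butyldimethylsilyl)oxy]-2-methoxy-6-methylbenzoate | O=C(CBr)[C@@](C)(OC(=O)c1c(C)cc(O[Si](C)(C)C(C)(C)C)cc1OC)[C@H](O[Si](C)(C)C(C)(C)C)CC#C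
F3 | step 12 | [(3S,4R)-3-({4-[(tert-butyldimethylsilyl)oxy]-2-methoxy-6-methylbenzoyl}oxy)-4-[(tert-butyldimethylsilyl)oxy]-3-methyl-2-oxohept-6-yn-1-yl]triphenylphosphonium bromide | O=C(C[P+](c1ccccc1)(c1ccccc1)c1ccccc1)[C@@](C)(OC(=O)c1c(C)cc(O[Si](C)(C)C(C)(C)C)cc1OC)[C@H](O[Si](C)(C)C(C)(C)C)CC#C.[Br-]
F4 | step 12 | (3S,4R)-4-[(tert-butyldimethylsilyl)oxy]-3-methyl-2-oxo-1-(triphenyl-λ5-phosphanylidene)hept-6-yn-3-yl 4-[(tert-butyldimethylsilyl)oxy]-2-methoxy-6-methylbenzoate | O=C(C=P(c1ccccc1)(c1ccccc1)c1ccccc1)[C@@](C)(OC(=O)c1c(C)cc(O[Si](C)(C)C(C)(C)C)cc1OC)[C@H](O[Si](C)(C)C(C)(C)C)CC#C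
F5 | step 12 | (3S,4R)-1-bromo-4-[(tert-butyldimethylsilyl)oxy]-3-methyl-2-oxo-1-(triphenyl-λ5-phosphanylidene)hept-6-yn-3-yl 4-[(tert-butyldimethylsilyl)oxy]-2-methoxy-6-methylbenzoate | O=C(C(Br)=P(c1ccccc1)(c1ccccc1)c1ccccc1)[C@@](C)(OC(=O)c1c(C)cc(O[Si](C)(C)C(C)(C)C)cc1OC)[C@H](O[Si](C)(C)C(C)(C)C)CC#C
F6 | step 5 | (2R,3R)-3-methylpent-4-yne-1,2,3-triol | C#C[C@@](C)(O)[C@H](O)CO
F7 | step 5 | (2R)-2-[(4R)-2,2-dimethyl-1,3-dioxolan-4-yl]but-3-yn-2-ol | C#C[C@@](C)(O)[C@H]1COC(C)(C)O1
F8 | step 5 | 4-[(tert-butyldimethylsilyl)oxy]-2-methoxy-6-methylbenzoyl chloride | COc1cc(O[Si](C)(C)C(C)(C)C)cc(C)c1C(Cl)=O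
F9 | step 5 | (2R)-2-[(4R)-2,2-dimethyl-1,3-dioxolan-4-yl]but-3-yn-2-yl 4-[(tert-butyldimethylsilyl)oxy]-2-methoxy-6-methylbenzoate | C#C[C@@](C)(OC(=O)c1c(C)cc(O[Si](C)(C)C(C)(C)C)cc1OC)[C@H]1COC(C)(C)O1
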